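## Retrosynthetic overview

1. The route rests on the trisubstituted C18=C19 alkene of the 28-membered macrocycle: C19 carries the carboxyl cis to C17 and the C20 methylene trans to it, so the ring is opened at C19–C20 to a C19 alkenyl iodide and a terminal C20=C21 alkene (B-alkyl Suzuki closure).
2. The (2E,4E)-2-iodo-dienoate comes from syn-hydrostannation and iodination of a C18≡C19 ynoate, itself made by Sonogashira coupling of an (E)-C16=C17 alkenyl iodide with 2-(trimethylsilyl)ethyl propiolate.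
3. The seco chain is joined at the O2–C3 ester (Yamaguchi) and the N27–C28 amide from three pieces: a C3–C17 acid, (S)-2-hydroxypentanoic acid (from L-norvaline) and a C20–C26 amine (from 2-deoxy-D-ribose, C25 set by a catalytic nitroaldol reaction).
4. The C3–C17 acid is cut at C11–C12 (Fukuyama ketone synthesis) into a C3–C11 thioester (desymmetrised meso-2,4-dimethylglutaric anhydride, Wittig chain extension) and a C12–C16 iodide (Evans allylation sets C15); Takai olefination gives C16=C17.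
5. Ring order: the single ring, the 28-membered macrocycle, is closed in step 34; ketal hydrolysis and fluoride deprotection follow.

Key step: step 34

Numbering used: C1 = propyl-bearing carbinol carbon of the hydroxy-acid unit, O2, C3 = ester carbonyl, C4 and C6 = methyl-bearing carbons, C11 = ketone, C15 = ethyl-bearing carbon, C16=C17, C18=C19 (C19 bears the carboxyl), C20–C26, N27, C28 = amide carbonyl. The target is (1S,4S,6S,15R,16E,18Z,22R,23S,25S).

Assumption 1: the (DHQD)2AQN-catalysed methanolysis in step 12 is taken to open the carbonyl next to the (S)-configured carbon of the meso anhydride; if the sense is the opposite, the pseudoenantiomeric (DHQ)2AQN is used.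

Assumption 2: in step 8 the antipode of the bis(oxazoline) ligand is chosen that sends the nitronate to the Re face of the C25 aldehyde, and catalyst control is taken to override the weak bias of the β-silyloxy group.

## Route

Step 1
Reactants: 1 L-norvaline
Product: 4 (S)-2-hydroxypentanoic acid, via diazonium carboxylate 2 (not isolated), via α-lactone 3 (not isolated)
Conditions: NaNO2, 1 M H2SO4, H2O, 0 °C → rt
Reagents that add atoms: water (O)
Why: Diazotisation of the α-amino acid (hydroxy-de-amination): the carboxylate displaces N2 with inversion to the α-lactone and water opens it with a second inversion, so C1 keeps the (S) configuration.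

Step 2
Reactants: 5 2-deoxy-D-ribose
Product: 6 (2R,3S)-4-(1,3-dithian-2-yl)butane-1,2,3-triol
Conditions: HS(CH2)3SH, conc. HCl, 0 °C
Reagents that add atoms: propane-1,3-dithiol (SCCCS)
Why: Acid-catalysed dithioacetalisation of the open-chain aldehyde masks C25 as a 1,3-dithiane and frees the three hydroxyls; C22 and C23 come unchanged from the sugar.

Step 3
Reactants: 6 dithiane triol
Product: 7 2-[(2S,3R)-2,3,4-tris(tert-butyldimethylsilyloxy)butyl]-1,3-dithiane
Conditions: t-BuMe2SiOTf (3.6 equiv), 2,6-lutidine, CH2Cl2, 0 °C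
Reagents that add atoms: tert-butyldimethylsilyl triflate (CC(C)(C)[Si](C)(C)OS(=O)(=O)C(F)(F)F)
Why: Exhaustive O-silylation with the silyl triflate and a hindered base protects all three hydroxyls.

Step 4
Reactants: 7 tris-silyl ether
Product: 8 (2R,3S)-2,3-bis(tert-butyldimethylsilyloxy)-4-(1,3-dithian-2-yl)butan-1-ol
Conditions: HF·pyridine, pyridine, THF, 0 °C
Reagents that add atoms: none
Why: Selective desilylation: the primary silyl ether is cleaved by buffered HF much faster than the secondary ones, without silyl migration or loss of the dithiane.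

Step 5
Reactants: 8 primary alcohol
Product: 9 (2S,3S)-2,3-bis(tert-butyldimethylsilyloxy)-4-(1,3-dithian-2-yl)butanal
Conditions: SO3·pyridine, DMSO, i-Pr2NEt, CH2Cl2, 0 °C
Reagents that add atoms: none
Why: Parikh–Doering oxidation gives the α-silyloxy aldehyde under cold, non-acidic conditions that spare the dithiane sulfur and the adjacent stereocentre.

Step 6
Reactants: 9 aldehyde
Product: 10 2-[(2S,3R)-2,3-bis(tert-butyldimethylsilyloxy)pent-4-en-1-yl]-1,3-dithiane
Conditions: Ph3PCH3Br, KN(SiMe3)2, THF, 0 °C; then 9, −78 → 0 °C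
Reagents that add atoms: methyltriphenylphosphonium bromide (C[P+](c1ccccc1)(c1ccccc1)c1ccccc1.[Br-])
Why: Wittig methylenation with the non-stabilised ylide adds C20 at low temperature without epimerising the α-silyloxy centre C22.

Step 7
Reactants: 10 alkenyl dithiane
Product: 11 (3S,4R)-3,4-bis(tert-butyldimethylsilyloxy)hex-5-enal
Conditions: MeI, CaCO3, MeCN/H2O (9:1), 45 °C
Reagents that add atoms: water (O)
Why: Alkylative dithiane hydrolysis (S-methylation, then buffered hydrolysis) unmasks the C25 aldehyde without acid that would cleave silyl ethers or cause β-elimination.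

Step 8
Reactants: 11 aldehyde
Product: 12 (2S,4S,5R)-4,5-bis(tert-butyldimethylsilyloxy)-1-nitrohept-6-en-2-ol
Conditions: CH3NO2 (10 equiv), Cu(OAc)2·H2O (5 mol %), 2,2'-(propane-2,2-diyl)bis(3a,8a-dihydro-8H-indeno[1,2-d]oxazole) (indabox, 5.5 mol %, antipode giving Re-face attack), EtOH, rt
Reagents that add atoms: nitromethane (C[N+](=O)[O-])
Why: Catalytic asymmetric Henry (nitroaldol) reaction: the chiral copper–bis(oxazoline) complex binds the aldehyde and delivers the nitronate to its Re face, setting C25 as (S) under catalyst control while adding C26 and the nitrogen.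

Step 9
Reactants: 12 nitro alcohol
Product: 13 (3R,4S,6S)-3,4,6-tris(tert-butyldimethylsilyloxy)-7-nitrohept-1-ene
Conditions: t-BuMe2SiOTf, 2,6-lutidine, CH2Cl2, −78 °C
Reagents that add atoms: tert-butyldimethylsilyl triflate (CC(C)(C)[Si](C)(C)OS(=O)(=O)C(F)(F)F)
Why: O-Silylation at low temperature with a weak hindered base is faster than retro-Henry cleavage or elimination of the β-nitro alcohol.

Step 10
Reactants: 13 nitro compound
Product: 14 (2S,4S,5R)-2,4,5-tris(tert-butyldimethylsilyloxy)hept-6-en-1-amine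
Conditions: Zn dust, AcOH, THF, 0 °C → rt; aq NaHCO3 work-up
Reagents that add atoms: none
Why: Dissolving-metal reduction of the primary nitroalkane to the amine leaves the terminal alkene and the silyl ethers untouched.

Step 11
Reactants: 4 (S)-2-hydroxypentanoic acid; 14 amine
Product: 16 (S)-2-hydroxy-N-[(2S,4S,5R)-2,4,5-tris(tert-butyldimethylsilyloxy)hept-6-en-1-yl]pentanamide, via benzotriazolyl ester 15 (not isolated)
Conditions: EDC·HCl, HOBt, CH2Cl2, 0 °C → rt
Reagents that add atoms: none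
Why: Carbodiimide/HOBt amide coupling forms N27–C28; the primary amine outcompetes the secondary α-hydroxyl, so the hydroxy acid is used unprotected.

Step 12
Reactants: 17 cis-2,4-dimethylglutaric anhydride (meso)
Product: 18 (2R,4S)-5-methoxy-2,4-dimethyl-5-oxopentanoic acid
Conditions: (DHQD)2AQN (30 mol %), MeOH (10 equiv), Et2O, −40 °C
Reagents that add atoms: methanol (CO)
Why: Cinchona-alkaloid-catalysed enantioselective alcoholysis (desymmetrisation) of the meso anhydride: the chiral amine directs methanol to one enantiotopic carbonyl, which fixes the absolute configuration of the syn methyl-bearing carbons C4 and C6.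

Step 13
Reactants: 18 hemiester
Product: 19 methyl (2S,4R)-5-hydroxy-2,4-dimethylpentanoate
Conditions: BH3·SMe2, THF, 0 °C → rt; MeOH quench
Reagents that add atoms: none
Why: Chemoselective borane reduction: the carboxylic acid is reduced through its acyloxyborane much faster than the methyl ester, giving the C7 alcohol.

Step 14
Reactants: 19 hydroxy ester (used at once to avoid lactonisation)
Product: 20 methyl (2S,4R)-2,4-dimethyl-5-oxopentanoate
Conditions: SO3·pyridine, DMSO, i-Pr2NEt, CH2Cl2, 0 °C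
Reagents that add atoms: none
Why: Parikh–Doering oxidation gives the α-methyl aldehyde under cold basic conditions without epimerisation at C6.

Step 15
Reactants: 20 aldehyde
Product: 21 (4Z,6R,8S)-9-methoxy-6,8-dimethyl-9-oxonon-4-enoic acid
Conditions: Ph3P(CH2)3CO2H Br (1.3 equiv), NaN(SiMe3)2 (2.6 equiv), THF, 0 °C; then 20, −78 °C → rt; pH 4 work-up
Reagents that add atoms: (3-carboxypropyl)triphenylphosphonium bromide (OC(=O)CCC[P+](c1ccccc1)(c1ccccc1)c1ccccc1.[Br-])
Why: Wittig olefination with the carboxylate-bearing non-stabilised ylide adds C8–C11 in one step, and the aldehyde is consumed at −78 °C before it can epimerise.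

Step 16
Reactants: 21 alkenoic acid
Product: 22 (6S,8S)-9-methoxy-6,8-dimethyl-9-oxononanoic acid
Conditions: H2 (1 atm), PtO2, EtOAc, rt
Reagents that add atoms: none
Why: Heterogeneous hydrogenation of the disubstituted alkene over PtO2, which causes little double-bond migration and so preserves the allylic centre C6.

Step 17
Reactants: 22 acid
Product: 24 methyl (2S,4S)-9-(ethylsulfanyl)-2,4-dimethyl-9-oxononanoate, via O-acylisourea 23 (not isolated)
Conditions: EtSH, EDC·HCl, DMAP (cat.), CH2Cl2, 0 °C → rt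
Reagents that add atoms: ethanethiol (CCS)
Why: Steglich-type thioesterification turns the C11 acid into the S-ethyl thioester needed for the Fukuyama coupling; the methyl ester is inert.

Step 18
Reactants: 25 (S)-4-benzyloxazolidin-2-one
Product: 27 (S)-4-benzyl-3-butanoyloxazolidin-2-one, via lithium oxazolidinide 26 (not isolated)
Conditions: n-BuLi, THF, −78 °C; then butanoyl chloride, −78 → 0 °C
Reagents that add atoms: butanoyl chloride (CCCC(=O)Cl)
Why: N-Acylation of the lithiated Evans auxiliary.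

Step 19
Reactants: 27 N-butanoyl imide
Product: 29 (S)-4-benzyl-3-[(R)-2-ethylpent-4-enoyl]oxazolidin-2-one, via sodium enolate 28 (not isolated)
Conditions: NaN(SiMe3)2, THF, −78 °C; then allyl iodide, −78 → −40 °C
Reagents that add atoms: allyl iodide (C=CCI)
Why: Evans asymmetric alkylation: the chelated (Z)-enolate is allylated on the face opposite the benzyl group, setting C15 as (R).

Step 20
Reactants: 29 allylated imide
Product: 30 (R)-2-ethylpent-4-en-1-ol
Conditions: LiBH4, H2O (1 equiv), Et2O, 0 °C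
Reagents that add atoms: none
Why: Reductive cleavage of the imide gives the C16 primary alcohol without touching C15 and returns the auxiliary.

Step 21
Reactants: 30 alcohol
Product: 31 tert-butyl{[(R)-2-ethylpent-4-en-1-yl]oxy}diphenylsilane
Conditions: t-BuPh2SiCl, imidazole, DMF, rt
Reagents that add atoms: tert-butyl(chloro)diphenylsilane (CC(C)(C)[Si](Cl)(c1ccccc1)c1ccccc1)
Why: Silylation of the primary alcohol as the acid-robust tert-butyldiphenylsilyl ether, which survives the later ketalisation.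

Step 22
Reactants: 31 silyl ether
Product: 33 tert-butyl{[(R)-2-ethyl-5-iodopentyl]oxy}diphenylsilane, via alkylzirconocene chloride 32 (not isolated)
Conditions: Cp2Zr(H)Cl (1.5 equiv), THF, rt; then I2, 0 °C
Reagents that add atoms: iodine (II)
Why: Hydrozirconation–iodination: zirconium adds to the terminal carbon (C12) of the monosubstituted alkene and iodinolysis of the C–Zr bond gives the primary iodide.

Step 23
Reactants: 33 iodide; 24 thioester
Product: 35 methyl (2S,4S,13R)-13-[(tert-butyldiphenylsilyloxy)methyl]-2,4-dimethyl-9-oxopentadecanoate, via alkylzinc iodide 34 (not isolated)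
Conditions: Zn dust (activated by BrCH2CH2Br and Me3SiCl), THF, 40 °C; then 24, PdCl2(PPh3)2 (5 mol %), toluene, rt; aq NH4Cl
Reagents that add atoms: none
Why: Fukuyama ketone synthesis: the alkylzinc iodide couples under palladium catalysis at the thioester C–S bond only, forming C11–C12 and leaving the methyl ester untouched.

Step 24
Reactants: 35 ketone
Product: 36 methyl (2S,4S)-8-{2-[(4R)-4-[(tert-butyldiphenylsilyloxy)methyl]hexyl]-1,3-dioxolan-2-yl}-2,4-dimethyloctanoate
Conditions: Me3SiOCH2CH2OSiMe3, Me3SiOTf (5 mol %), CH2Cl2, −78 → −20 °C; pyridine quench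
Reagents that add atoms: 1,2-bis(trimethylsilyloxy)ethane (C[Si](C)(C)OCCO[Si](C)(C)C)
Why: Noyori ketalisation under aprotic conditions masks the C11 ketone as the dioxolane without cleaving the silyl ether or the ester.

Step 25
Reactants: 36 silyl ether ketal
Product: 37 methyl (2S,4S)-8-{2-[(4R)-4-(hydroxymethyl)hexyl]-1,3-dioxolan-2-yl}-2,4-dimethyloctanoate
Conditions: Bu4NF, THF, rt; aq NH4Cl
Reagents that add atoms: none
Why: Fluoride-induced desilylation frees the C16 alcohol; the ester and ketal are stable.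

Step 26
Reactants: 37 alcohol
Product: 38 methyl (2S,4S)-8-{2-[(4R)-4-formylhexyl]-1,3-dioxolan-2-yl}-2,4-dimethyloctanoate
Conditions: SO3·pyridine, DMSO, i-Pr2NEt, CH2Cl2, 0 °C
Reagents that add atoms: none
Why: Parikh–Doering oxidation is acid-free and cold, so the ketal and the α-ethyl centre C15 are kept.

Step 27
Reactants: 38 aldehyde
Product: 39 methyl (2S,4S)-8-{2-[(4R,5E)-4-ethyl-6-iodohex-5-en-1-yl]-1,3-dioxolan-2-yl}-2,4-dimethyloctanoate
Conditions: CrCl2 (6 equiv), CHI3 (2 equiv), THF/1,4-dioxane, 0 °C → rt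
Reagents that add atoms: iodoform (IC(I)I)
Why: Takai olefination: the geminal dichromium species from CHI3 adds to the aldehyde and eliminates to the (E)-C16=C17 alkenyl iodide under conditions that do not enolise the aldehyde.

Step 28
Reactants: 39 methyl ester
Product: 40 (2S,4S)-8-{2-[(4R,5E)-4-ethyl-6-iodohex-5-en-1-yl]-1,3-dioxolan-2-yl}-2,4-dimethyloctanoic acid
Conditions: LiOH·H2O, THF/MeOH/H2O, rt → 40 °C; citric acid to pH 4
Reagents that add atoms: lithium hydroxide ([Li+].[OH-])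
Why: Saponification: hydroxide attacks the ester carbonyl and does not deprotonate C4, and the pH 4 work-up keeps the ketal.

Step 29
Reactants: 40 acid; 16 hydroxy amide
Product: 42 seco alkenyl iodide (O2–C3 ester of acid 40 on the C1 hydroxyl of amide 16), via mixed anhydride 41 (not isolated)
Conditions: 2,4,6-trichlorobenzoyl chloride, Et3N, THF, rt; then 16, DMAP, toluene, rt
Reagents that add atoms: none
Why: Yamaguchi esterification: the mixed anhydride reacts at its aliphatic carbonyl with the secondary α-hydroxyl under DMAP catalysis, forming the O2–C3 ester with C1 and C4 unchanged.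

Step 30
Reactants: 43 propiolic acid
Product: 45 2-(trimethylsilyl)ethyl prop-2-ynoate, via O-acylisourea 44 (not isolated)
Conditions: Me3SiCH2CH2OH, DCC, DMAP (cat.), CH2Cl2, −20 → 0 °C
Reagents that add atoms: 2-(trimethylsilyl)ethanol (C[Si](C)(C)CCO)
Why: Steglich esterification at low temperature gives the fluoride-cleavable propiolate ester without polymerising the ynoate.

Step 31
Reactants: 42 seco alkenyl iodide; 45 propiolate ester
Product: 46 seco enynoate (C17–C18 bond formed; (16E)-en-18-ynoate 2-(trimethylsilyl)ethyl ester)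
Conditions: PdCl2(PPh3)2 (5 mol %), CuI (10 mol %), i-Pr2NEt (2 equiv), THF, 0 °C → rt, slow addition of 45
Reagents that add atoms: none
Why: Sonogashira coupling of the (E)-alkenyl iodide with the terminal ynoate retains the alkene geometry, and the hindered amine base does not add to the propiolate.

Step 32
Reactants: 46 seco enynoate
Product: 47 seco C19 stannane ((2E,4E)-2-(tributylstannyl)dienoate)
Conditions: Bu3SnH (1.2 equiv), Pd(PPh3)4 (5 mol %), THF, 0 °C
Reagents that add atoms: tributyltin hydride (CCCC[SnH](CCCC)CCCC)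
Why: Palladium-catalysed hydrostannation of the ynoate is a syn addition that puts hydride on the β-carbon C18 and tin on the ester-bearing C19, so C17 and the carboxyl end up cis; the terminal alkene is inert.

Step 33
Reactants: 47 stannane
Product: 48 seco C19 iodide ((2E,4E)-2-iodo-dienoate; cyclisation precursor)
Conditions: I2 (1.05 equiv), CH2Cl2, 0 °C; aq Na2S2O3
Reagents that add atoms: iodine (II)
Why: Iododestannylation (electrophilic ipso substitution) replaces tin by iodine with retention of the alkene geometry.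

Step 34
Reactants: 48 seco C19 iodide
Product: 50 protected macrocycle (C11 dioxolane; C22, C23 and C25 silyl ethers; C19 2-(trimethylsilyl)ethyl ester), via B-alkyl-9-BBN adduct 49 (not isolated)
Conditions: 9-BBN dimer (3 equiv B–H), THF, 0 °C → rt; H2O; then slow addition to Pd(dppf)Cl2·CH2Cl2 (20 mol %), AsPh3 (40 mol %), Cs2CO3 (5 equiv), DMF/THF/H2O, 45 °C, final 1 mM
Reagents that add atoms: none
Why: 9-BBN adds anti-Markovnikov to the only monosubstituted alkene (C20=C21) and puts boron on C20; base forms the borate, zerovalent palladium inserts into the C19–I bond with retention, the primary C20 alkyl group moves from boron to palladium and reductive elimination forms C19–C20. The closest known reaction type is the B-alkyl Suzuki–Miyaura macrocyclisation of an alkenyl iodide with an alkylborane made in situ from a terminal alkene. The 28-membered ring closes end to end by this intramolecular C(sp2)–C(sp3) coupling, both carbons of the new bond becoming ring atoms, and slow addition at high dilution favours ring closure over oligomer formation. No stereocentre is created; the (18Z) geometry (carboxyl cis to C17) is inherited from iodide 48 because oxidative addition and reductive elimination are stereoretentive. Chemoselective hydroboration rests on the bulk of 9-BBN and on the electron-poor, more substituted C16–C19 dienoate, and the wide-bite-angle dppf ligand with AsPh3 speeds reductive elimination ahead of β-hydride loss.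

Step 35
Reactants: 50 protected macrocycle
Product: 51 C11 ketone macrocycle (silyl ethers and 2-(trimethylsilyl)ethyl ester retained)
Conditions: PPTS, acetone/H2O (10:1), 50 °C
Reagents that add atoms: water (O)
Why: Mild acid-catalysed ketal hydrolysis frees the C11 ketone while the secondary silyl ethers and the silylethyl ester are stable.

Step 36
Reactants: 51 ketone macrocycle
Product: 52 CNP0182412.1 (target)
Conditions: Bu4NF/AcOH (1:1), THF, rt → 40 °C; pH 4 phosphate buffer work-up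
Reagents that add atoms: none
Why: Buffered fluoride desilylation removes the three silyl ethers and fragments the 2-(trimethylsilyl)ethyl ester (ethene and Me3SiF) to the free C19 acid, the acetic acid buffer protecting the ring ester from base.

## Compound list

1 | L-norvaline, (S)-2-aminopentanoic acid | CCC[C@H](N)C(=O)O | starting material
2 | (S)-1-carboxylatobutane-1-diazonium | CCC[C@H]([N+]#N)C(=O)[O-] | intermediate
3 | (R)-3-propyloxiran-2-one | CCC[C@H]1OC1=O | intermediate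
4 | (S)-2-hydroxypentanoic acid | CCC[C@H](O)C(=O)O | intermediate
5 | 2-deoxy-D-ribose (open-chain form) | O=CC[C@H](O)[C@H](O)CO | starting material
6 | (2R,3S)-4-(1,3-dithian-2-yl)butane-1,2,3-triol | S1CCCSC1C[C@H](O)[C@H](O)CO | intermediate
7 | 2-[(2S,3R)-2,3,4-tris(tert-butyldimethylsilyloxy)butyl]-1,3-dithiane | S1CCCSC1C[C@H](O[Si](C)(C)C(C)(C)C)[C@H](O[Si](C)(C)C(C)(C)C)CO[Si](C)(C)C(C)(C)C | intermediate
8 | (2R,3S)-2,3-bis(tert-butyldimethylsilyloxy)-4-(1,3-dithian-2-yl)butan-1-ol | S1CCCSC1C[C@H](O[Si](C)(C)C(C)(C)C)[C@H](O[Si](C)(C)C(C)(C)C)CO | intermediate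
9 | (2S,3S)-2,3-bis(tert-butyldimethylsilyloxy)-4-(1,3-dithian-2-yl)butanal | S1CCCSC1C[C@H](O[Si](C)(C)C(C)(C)C)[C@H](O[Si](C)(C)C(C)(C)C)C=O | intermediate
10 | 2-[(2S,3R)-2,3-bis(tert-butyldimethylsilyloxy)pent-4-en-1-yl]-1,3-dithiane | S1CCCSC1C[C@H](O[Si](C)(C)C(C)(C)C)[C@H](O[Si](C)(C)C(C)(C)C)C=C | intermediate
11 | (3S,4R)-3,4-bis(tert-butyldimethylsilyloxy)hex-5-enal | O=CC[C@H](O[Si](C)(C)C(C)(C)C)[C@H](O[Si](C)(C)C(C)(C)C)C=C | intermediate
12 | (2S,4S,5R)-4,5-bis(tert-butyldimethylsilyloxy)-1-nitrohept-6-en-2-ol | [O-][N+](=O)C[C@@H](O)C[C@H](O[Si](C)(C)C(C)(C)C)[C@H](O[Si](C)(C)C(C)(C)C)C=C | intermediate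
13 | (3R,4S,6S)-3,4,6-tris(tert-butyldimethylsilyloxy)-7-nitrohept-1-ene | [O-][N+](=O)C[C@@H](O[Si](C)(C)C(C)(C)C)C[C@H](O[Si](C)(C)C(C)(C)C)[C@H](O[Si](C)(C)C(C)(C)C)C=C | intermediate
14 | (2S,4S,5R)-2,4,5-tris(tert-butyldimethylsilyloxy)hept-6-en-1-amine | NC[C@@H](O[Si](C)(C)C(C)(C)C)C[C@H](O[Si](C)(C)C(C)(C)C)[C@H](O[Si](C)(C)C(C)(C)C)C=C | intermediate
15 | benzotriazol-1-yl (S)-2-hydroxypentanoate | CCC[C@H](O)C(=O)On1nnc2ccccc12 | intermediate
16 | (S)-2-hydroxy-N-[(2S,4S,5R)-2,4,5-tris(tert-butyldimethylsilyloxy)hept-6-en-1-yl]pentanamide | CCC[C@H](O)C(=O)NC[C@@H](O[Si](C)(C)C(C)(C)C)C[C@H](O[Si](C)(C)C(C)(C)C)[C@H](O[Si](C)(C)C(C)(C)C)C=C | intermediate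
17 | cis-2,4-dimethylglutaric anhydride, (3R,5S)-3,5-dimethyloxane-2,6-dione (meso) | C[C@H]1C[C@@H](C)C(=O)OC1=O | starting material
18 | (2R,4S)-5-methoxy-2,4-dimethyl-5-oxopentanoic acid | COC(=O)[C@@H](C)C[C@@H](C)C(=O)O | intermediate
19 | methyl (2S,4R)-5-hydroxy-2,4-dimethylpentanoate | COC(=O)[C@@H](C)C[C@@H](C)CO | intermediate
20 | methyl (2S,4R)-2,4-dimethyl-5-oxopentanoate | COC(=O)[C@@H](C)C[C@@H](C)C=O | intermediate
21 | (4Z,6R,8S)-9-methoxy-6,8-dimethyl-9-oxonon-4-enoic acid | COC(=O)[C@@H](C)C[C@@H](C)/C=C\CCC(=O)O | intermediate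
22 | (6S,8S)-9-methoxy-6,8-dimethyl-9-oxononanoic acid | COC(=O)[C@@H](C)C[C@@H](C)CCCCC(=O)O | intermediate
23 | O-acylisourea of acid 22 with EDC | COC(=O)[C@@H](C)C[C@@H](C)CCCCC(=O)OC(=NCC)NCCCN(C)C | intermediate
24 | methyl (2S,4S)-9-(ethylsulfanyl)-2,4-dimethyl-9-oxononanoate | COC(=O)[C@@H](C)C[C@@H](C)CCCCC(=O)SCC | intermediate
25 | (S)-4-benzyloxazolidin-2-one | O=C1OC[C@H](Cc2ccccc2)N1 | starting material
26 | lithium (S)-4-benzyl-2-oxooxazolidin-3-ide | [Li+].O=C1OC[C@H](Cc2ccccc2)[N-]1 | intermediate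
27 | (S)-4-benzyl-3-butanoyloxazolidin-2-one | CCCC(=O)N1[C@@H](Cc2ccccc2)COC1=O | intermediate
28 | sodium (Z)-enolate of imide 27 | [Na+].CC/C=C(\[O-])N1[C@@H](Cc2ccccc2)COC1=O | intermediate
29 | (S)-4-benzyl-3-[(R)-2-ethylpent-4-enoyl]oxazolidin-2-one | C=CC[C@@H](CC)C(=O)N1[C@@H](Cc2ccccc2)COC1=O | intermediate
30 | (R)-2-ethylpent-4-en-1-ol | C=CC[C@@H](CC)CO | intermediate
31 | tert-butyl{[(R)-2-ethylpent-4-en-1-yl]oxy}diphenylsilane | C=CC[C@@H](CC)CO[Si](c1ccccc1)(c1ccccc1)C(C)(C)C | intermediate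
32 | chlorobis(cyclopentadienyl)[(R)-5-(tert-butyldiphenylsilyloxy)-4-ethylpentyl]zirconium (cyclopentadienyl rings drawn σ-bound) | Cl[Zr](CCC[C@@H](CC)CO[Si](c1ccccc1)(c1ccccc1)C(C)(C)C)(C1C=CC=C1)C1C=CC=C1 | intermediate
33 | tert-butyl{[(R)-2-ethyl-5-iodopentyl]oxy}diphenylsilane | ICCC[C@@H](CC)CO[Si](c1ccccc1)(c1ccccc1)C(C)(C)C | intermediate
34 | [(R)-5-(tert-butyldiphenylsilyloxy)-4-ethylpentyl]zinc iodide | I[Zn]CCC[C@@H](CC)CO[Si](c1ccccc1)(c1ccccc1)C(C)(C)C | intermediate
35 | methyl (2S,4S,13R)-13-[(tert-butyldiphenylsilyloxy)methyl]-2,4-dimethyl-9-oxopentadecanoate | COC(=O)[C@@H](C)C[C@@H](C)CCCCC(=O)CCC[C@@H](CC)CO[Si](c1ccccc1)(c1ccccc1)C(C)(C)C | intermediate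
36 | methyl (2S,4S)-8-{2-[(4R)-4-[(tert-butyldiphenylsilyloxy)methyl]hexyl]-1,3-dioxolan-2-yl}-2,4-dimethyloctanoate | COC(=O)[C@@H](C)C[C@@H](C)CCCCC1(OCCO1)CCC[C@@H](CC)CO[Si](c1ccccc1)(c1ccccc1)C(C)(C)C | intermediate
37 | methyl (2S,4S)-8-{2-[(4R)-4-(hydroxymethyl)hexyl]-1,3-dioxolan-2-yl}-2,4-dimethyloctanoate | COC(=O)[C@@H](C)C[C@@H](C)CCCCC1(OCCO1)CCC[C@@H](CC)CO | intermediate
38 | methyl (2S,4S)-8-{2-[(4R)-4-formylhexyl]-1,3-dioxolan-2-yl}-2,4-dimethyloctanoate | COC(=O)[C@@H](C)C[C@@H](C)CCCCC1(OCCO1)CCC[C@@H](CC)C=O | intermediate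
39 | methyl (2S,4S)-8-{2-[(4R,5E)-4-ethyl-6-iodohex-5-en-1-yl]-1,3-dioxolan-2-yl}-2,4-dimethyloctanoate | COC(=O)[C@@H](C)C[C@@H](C)CCCCC1(OCCO1)CCC[C@@H](CC)/C=C/I | intermediate
40 | (2S,4S)-8-{2-[(4R,5E)-4-ethyl-6-iodohex-5-en-1-yl]-1,3-dioxolan-2-yl}-2,4-dimethyloctanoic acid | OC(=O)[C@@H](C)C[C@@H](C)CCCCC1(OCCO1)CCC[C@@H](CC)/C=C/I | intermediate
41 | mixed anhydride of acid 40 with 2,4,6-trichlorobenzoic acid | O=C(OC(=O)[C@@H](C)C[C@@H](C)CCCCC1(OCCO1)CCC[C@@H](CC)/C=C/I)c1c(Cl)cc(Cl)cc1Cl | intermediate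
42 | seco alkenyl iodide: (S)-1-oxo-1-{[(2S,4S,5R)-2,4,5-tris(tert-butyldimethylsilyloxy)hept-6-en-1-yl]amino}pentan-2-yl (2S,4S)-8-{2-[(4R,5E)-4-ethyl-6-iodohex-5-en-1-yl]-1,3-dioxolan-2-yl}-2,4-dimethyloctanoate | C=C[C@@H](O[Si](C)(C)C(C)(C)C)[C@@H](O[Si](C)(C)C(C)(C)C)C[C@H](O[Si](C)(C)C(C)(C)C)CNC(=O)[C@H](CCC)OC(=O)[C@@H](C)C[C@@H](C)CCCCC1(OCCO1)CCC[C@@H](CC)/C=C/I | intermediate
43 | propiolic acid | C#CC(=O)O | starting material
44 | O-acylisourea of propiolic acid with DCC | C#CC(=O)OC(=NC1CCCCC1)NC1CCCCC1 | intermediate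
45 | 2-(trimethylsilyl)ethyl prop-2-ynoate | C#CC(=O)OCC[Si](C)(C)C | intermediate
46 | seco enynoate: as 42 but with the side chain (4R,5E)-4-ethyl-9-oxo-9-[2-(trimethylsilyl)ethoxy]non-5-en-7-yn-1-yl on the dioxolane | C=C[C@@H](O[Si](C)(C)C(C)(C)C)[C@@H](O[Si](C)(C)C(C)(C)C)C[C@H](O[Si](C)(C)C(C)(C)C)CNC(=O)[C@H](CCC)OC(=O)[C@@H](C)C[C@@H](C)CCCCC1(OCCO1)CCC[C@@H](CC)/C=C/C#CC(=O)OCC[Si](C)(C)C | intermediate
47 | seco C19 stannane: side chain (4R,5E,7E)-4-ethyl-9-oxo-8-(tributylstannyl)-9-[2-(trimethylsilyl)ethoxy]nona-5,7-dien-1-yl | C=C[C@@H](O[Si](C)(C)C(C)(C)C)[C@@H](O[Si](C)(C)C(C)(C)C)C[C@H](O[Si](C)(C)C(C)(C)C)CNC(=O)[C@H](CCC)OC(=O)[C@@H](C)C[C@@H](C)CCCCC1(OCCO1)CCC[C@@H](CC)/C=C/C=C(/[Sn](CCCC)(CCCC)CCCC)C(=O)OCC[Si](C)(C)C | intermediate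
48 | seco C19 iodide: side chain (4R,5E,7E)-4-ethyl-8-iodo-9-oxo-9-[2-(trimethylsilyl)ethoxy]nona-5,7-dien-1-yl; terminal C20=C21 alkene | C=C[C@@H](O[Si](C)(C)C(C)(C)C)[C@@H](O[Si](C)(C)C(C)(C)C)C[C@H](O[Si](C)(C)C(C)(C)C)CNC(=O)[C@H](CCC)OC(=O)[C@@H](C)C[C@@H](C)CCCCC1(OCCO1)CCC[C@@H](CC)/C=C/C=C(/I)C(=O)OCC[Si](C)(C)C | intermediate
49 | B-alkyl-9-BBN adduct of 48 (9-borabicyclo[3.3.1]nonan-9-yl on C20) | C(C[C@@H](O[Si](C)(C)C(C)(C)C)[C@@H](O[Si](C)(C)C(C)(C)C)C[C@H](O[Si](C)(C)C(C)(C)C)CNC(=O)[C@H](CCC)OC(=O)[C@@H](C)C[C@@H](C)CCCCC1(OCCO1)CCC[C@@H](CC)/C=C/C=C(/I)C(=O)OCC[Si](C)(C)C)B1C2CCCC1CCC2 | intermediate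
50 | protected macrocycle: (1S,4S,6S,15R,16E,18Z,22R,23S,25S) 28-membered ring with C11 ethylene ketal, tert-butyldimethylsilyl ethers on O22, O23 and O25, 2-(trimethylsilyl)ethyl ester on C19 | CCC[C@@H]1OC(=O)[C@@H](C)C[C@@H](C)CCCCC2(OCCO2)CCC[C@@H](CC)/C=C/C=C(\C(=O)OCC[Si](C)(C)C)CC[C@@H](O[Si](C)(C)C(C)(C)C)[C@@H](O[Si](C)(C)C(C)(C)C)C[C@H](O[Si](C)(C)C(C)(C)C)CNC1=O | intermediate
51 | C11 ketone macrocycle (three silyl ethers and silylethyl ester retained) | CCC[C@@H]1OC(=O)[C@@H](C)C[C@@H](C)CCCCC(=O)CCC[C@@H](CC)/C=C/C=C(\C(=O)OCC[Si](C)(C)C)CC[C@@H](O[Si](C)(C)C(C)(C)C)[C@@H](O[Si](C)(C)C(C)(C)C)C[C@H](O[Si](C)(C)C(C)(C)C)CNC1=O | intermediate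
52 | CNP0182412.1 | CCC[C@@H]1OC(=O)[C@@H](C)C[C@@H](C)CCCCC(=O)CCC[C@@H](CC)/C=C/C=C(\C(=O)O)CC[C@@H](O)[C@@H](O)C[C@H](O)CNC1=O | target

## Summary

Total step count: 36.

Longest linear sequence: 19 steps, from anhydride 17 to target 52 (steps 12–17, 23–29, 31–36).

Steps most likely to fail:

1. Step 34 (ring closure). The borane may couple between molecules and give oligomers, boron may be lost by protodeboronation, or the alkylpalladium species may lose a β-hydride before the large ring closes. Fallback, setting out from methyl ester 39 and hydroxy amide 16 and returning at macrocycle 50: the C19–C20 bond is made between two molecules and the ring is closed at the O2–C3 ester instead. Ester 39 is carried through the conditions of steps 31–33 to the enynoate methyl ester F1, the C19 stannane F2 and the iodo-dienoate methyl ester F3. Amide 16 is hydroborated with 9-BBN (one extra equivalent for the hydroxyl) to the bis-borylated amide F4, which is coupled with F3 under Pd(dppf)Cl2/AsPh3/Cs2CO3 at ordinary concentration to the open-chain hydroxy methyl ester F5. Me3SnOH in 1,2-dichloroethane at 80 °C cleaves the methyl ester selectively to the seco acid F6, and Yamaguchi macrolactonisation through the mixed anhydride F7 (slow addition to DMAP in toluene) gives 50.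

2. Step 8 (nitroaldol). Facial selectivity at C25 may be poor if the catalyst and the β,γ-bis(silyloxy) aldehyde are mismatched, and the aldehyde may lose silanol by β-elimination. Fallback, setting out from aldehyde 11 and returning at amine 14: C25 is set by resolution of a terminal epoxide. Corey–Chaykovsky methylenation (Me3SI, KN(SiMe3)2, THF, −10 °C) gives the epoxide epimer mixture F8. Hydrolytic kinetic resolution with (S,S)-(salen)Co(OAc) and 0.55 equiv H2O (the antipode that hydrolyses the 25R epimer) leaves the (25S)-epoxide F9. NaN3/NH4Cl in MeOH/H2O opens it at C26 to the azido alcohol F10, t-BuMe2SiOTf/2,6-lutidine gives the azido silyl ether F11, and Zn/NH4Cl in EtOH/H2O reduces the azide to amine 14.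

3. Step 32 (hydrostannation). Tin may leak to C18 or add across the conjugated enyne in another sense, and palladium hydride may isomerise the diene, giving inseparable regio- and stereoisomers. Fallback, setting out from alkenyl iodide 42 and returning at macrocycle 50: the C18=C19 geometry is set by olefination instead of hydrometallation. Palladium-catalysed reductive carbonylation (CO, Bu3SnH added slowly, Pd(PPh3)4, THF, 50 °C) converts 42 into the (E)-enal F12. Horner–Wadsworth–Emmons reaction with 2-(trimethylsilyl)ethyl bis(2,2,2-trifluoroethyl)phosphonobromoacetate (t-BuOK, 18-crown-6, THF, −78 °C) gives the (2E,4E)-2-bromo-dienoate F13, with bromine trans to C17. This is hydroborated to the B-alkyl-9-BBN adduct F14 and cyclised under the conditions of step 34 to 50.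

Further compounds
F1 | step 34 | methyl (2S,4S)-8-{2-[(4R,5E)-4-ethyl-9-oxo-9-[2-(trimethylsilyl)ethoxy]non-5-en-7-yn-1-yl]-1,3-dioxolan-2-yl}-2,4-dimethyloctanoate | COC(=O)[C@@H](C)C[C@@H](C)CCCCC1(OCCO1)CCC[C@@H](CC)/C=C/C#CC(=O)OCC[Si](C)(C)C
F2 | step 34 | methyl (2S,4S)-8-{2-[(4R,5E,7E)-4-ethyl-9-oxo-8-(tributylstannyl)-9-[2-(trimethylsilyl)ethoxy]nona-5,7-dien-1-yl]-1,3-dioxolan-2-yl}-2,4-dimethyloctanoate | COC(=O)[C@@H](C)C[C@@H](C)CCCCC1(OCCO1)CCC[C@@H](CC)/C=C/C=C(/[Sn](CCCC)(CCCC)CCCC)C(=O)OCC[Si](C)(C)C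
F3 | step 34 | methyl (2S,4S)-8-{2-[(4R,5E,7E)-4-ethyl-8-iodo-9-oxo-9-[2-(trimethylsilyl)ethoxy]nona-5,7-dien-1-yl]-1,3-dioxolan-2-yl}-2,4-dimethyloctanoate | COC(=O)[C@@H](C)C[C@@H](C)CCCCC1(OCCO1)CCC[C@@H](CC)/C=C/C=C(/I)C(=O)OCC[Si](C)(C)C
F4 | step 34 | bis-borylated amide: 16 with 9-borabicyclo[3.3.1]nonan-9-yl on C20 and on the C1 oxygen | CCC[C@H](OB1C2CCCC1CCC2)C(=O)NC[C@@H](O[Si](C)(C)C(C)(C)C)C[C@H](O[Si](C)(C)C(C)(C)C)[C@H](O[Si](C)(C)C(C)(C)C)CCB1C2CCCC1CCC2
F5 | step 34 | open-chain hydroxy methyl ester (C19–C20 bond formed; C3 methyl ester; free C1 hydroxyl) | COC(=O)[C@@H](C)C[C@@H](C)CCCCC1(OCCO1)CCC[C@@H](CC)/C=C/C=C(\C(=O)OCC[Si](C)(C)C)CC[C@@H](O[Si](C)(C)C(C)(C)C)[C@@H](O[Si](C)(C)C(C)(C)C)C[C@H](O[Si](C)(C)C(C)(C)C)CNC(=O)[C@@H](O)CCC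
F6 | step 34 | seco acid (C3 carboxylic acid; free C1 hydroxyl) | OC(=O)[C@@H](C)C[C@@H](C)CCCCC1(OCCO1)CCC[C@@H](CC)/C=C/C=C(\C(=O)OCC[Si](C)(C)C)CC[C@@H](O[Si](C)(C)C(C)(C)C)[C@@H](O[Si](C)(C)C(C)(C)C)C[C@H](O[Si](C)(C)C(C)(C)C)CNC(=O)[C@@H](O)CCC
F7 | step 34 | mixed anhydride of seco acid F6 with 2,4,6-trichlorobenzoic acid | Clc1cc(Cl)c(C(=O)OC(=O)[C@@H](C)C[C@@H](C)CCCCC2(OCCO2)CCC[C@@H](CC)/C=C/C=C(\C(=O)OCC[Si](C)(C)C)CC[C@@H](O[Si](C)(C)C(C)(C)C)[C@@H](O[Si](C)(C)C(C)(C)C)C[C@H](O[Si](C)(C)C(C)(C)C)CNC(=O)[C@@H](O)CCC)c(Cl)c1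
F8 | step 8 | (3R,4S)-3,4-bis(tert-butyldimethylsilyloxy)-5-(oxiran-2-yl)pent-1-ene (both epimers at the oxirane carbon) | C1OC1C[C@H](O[Si](C)(C)C(C)(C)C)[C@H](O[Si](C)(C)C(C)(C)C)C=C
F9 | step 8 | (3R,4S)-3,4-bis(tert-butyldimethylsilyloxy)-5-[(2S)-oxiran-2-yl]pent-1-ene | C1O[C@H]1C[C@H](O[Si](C)(C)C(C)(C)C)[C@H](O[Si](C)(C)C(C)(C)C)C=C
F10 | step 8 | (2S,4S,5R)-1-azido-4,5-bis(tert-butyldimethylsilyloxy)hept-6-en-2-ol | [N-]=[N+]=NC[C@@H](O)C[C@H](O[Si](C)(C)C(C)(C)C)[C@H](O[Si](C)(C)C(C)(C)C)C=C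
F11 | step 8 | (3R,4S,6S)-7-azido-3,4,6-tris(tert-butyldimethylsilyloxy)hept-1-ene | [N-]=[N+]=NC[C@@H](O[Si](C)(C)C(C)(C)C)C[C@H](O[Si](C)(C)C(C)(C)C)[C@H](O[Si](C)(C)C(C)(C)C)C=C
F12 | step 32 | seco (E)-enal: 42 with the C17 iodine replaced by a formyl group (C18) | C=C[C@@H](O[Si](C)(C)C(C)(C)C)[C@@H](O[Si](C)(C)C(C)(C)C)C[C@H](O[Si](C)(C)C(C)(C)C)CNC(=O)[C@H](CCC)OC(=O)[C@@H](C)C[C@@H](C)CCCCC1(OCCO1)CCC[C@@H](CC)/C=C/C=O
F13 | step 32 | seco C19 bromide ((2E,4E)-2-bromo-dienoate 2-(trimethylsilyl)ethyl ester) | C=C[C@@H](O[Si](C)(C)C(C)(C)C)[C@@H](O[Si](C)(C)C(C)(C)C)C[C@H](O[Si](C)(C)C(C)(C)C)CNC(=O)[C@H](CCC)OC(=O)[C@@H](C)C[C@@H](C)CCCCC1(OCCO1)CCC[C@@H](CC)/C=C/C=C(/Br)C(=O)OCC[Si](C)(C)C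
F14 | step 32 | B-alkyl-9-BBN adduct of bromide F13 (boron on C20) | C(C[C@@H](O[Si](C)(C)C(C)(C)C)[C@@H](O[Si](C)(C)C(C)(C)C)C[C@H](O[Si](C)(C)C(C)(C)C)CNC(=O)[C@H](CCC)OC(=O)[C@@H](C)C[C@@H](C)CCCCC1(OCCO1)CCC[C@@H](CC)/C=C/C=C(/Br)C(=O)OCC[Si](C)(C)C)B1C2CCCC1CCC2
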